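Atom labels used throughout: ring C1 (side chain), C2 (OH), C3 (O-angelate), C4 (Me, OH), C5 (Cl), C6 (CH2); chain C7 (=CH2), C8 (O-angelate), C9, C10 and C11 (epoxide).
Retrosynthesis: cut the C10–C11 epoxide oxygen, the C3 and C8 ester C–O bonds, C5–Cl (back to a C4–C5 epoxide, then the ring alkene), C7–C8 (alkenyl triflate plus aldehyde), the methyl carbon on C7 (methyl ketone from an acid) and, as the central cut, the ring bond C1–C6.
Enabling feature: C7–C1–C2(O)–C3(O)–C4(O) is a 2-deoxypentonic acid; closed as a δ-lactone through the C4 oxygen with a vinyl group (future C5 and C6) on C4, it is an allylic ester whose ketene acetal can shift [3,3], closing the carbocycle C1–C6 while the lactone ring opens.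
Forward order: 2-deoxy-D-ribose gives the acetonide lactone, which is opened, oxidised, vinylated to a vinyl ketone and methylated so that it re-closes as the 6-methyl-6-vinyl lactone; the ring contraction forms the only carbocycle; the chain is joined at C7, the ring alkene becomes the chlorohydrin, and the last acylation and the side-chain epoxidation follow.
Stereochemistry: C2 and C3 come from the sugar, C4 of the lactone from chelation-controlled methyl addition, C1 from C4 by chirality transfer in the [3,3] shift, C8 from a CBS reduction, C4 and C5 from hydroxyl-directed epoxidation and anti opening by chloride, C10 from a Shi epoxidation.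

Key step: step 8

Remark: 2-deoxy-D-ribose is written open-chain but reacts as its pyranose; 4-methylpent-3-en-1-ol, angelic acid and vinylmagnesium bromide are taken as commercial.

Step 1
Reactants: 1 2-deoxy-D-ribose
Product: 2 2-deoxy-3,4-O-isopropylidene-D-erythro-pentopyranose (lactol, anomer mixture)
Conditions: 2-methoxypropene, PPTS (cat.), EtOAc, 0 °C to rt
Reagents that add atoms: 2-methoxypropene, COC(C)=C
Why: Acid-catalysed acetalisation with an enol ether takes the pyranose form, in which only the cis-3,4-diol can form a dioxolane, so the hemiacetal stays free and C2 and C3 of the target are fixed with the sugar's configuration.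

Step 2
Reactants: 2 2-deoxy-3,4-O-isopropylidene-D-erythro-pentopyranose
Product: 3 2-deoxy-3,4-O-isopropylidene-D-erythro-pentono-1,5-lactone
Conditions: TEMPO (cat.), PhI(OAc)2, CH2Cl2, rt
Reagents that add atoms: none
Why: Oxoammonium (TEMPO) oxidation of a lactol to the lactone, which touches no stereocentre.

Step 3
Reactants: 3 2-deoxy-3,4-O-isopropylidene-D-erythro-pentono-1,5-lactone
Product: 4 methyl 2-[(4S,5R)-5-(hydroxymethyl)-2,2-dimethyl-1,3-dioxolan-4-yl]acetate
Conditions: K2CO3 (cat.), MeOH, 0 °C; AcOH to neutrality, concentrate cold, use at once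
Reagents that add atoms: methanol, CO
Why: Base-catalysed transesterification (lactone methanolysis) opens the δ-lactone in excess methanol, and the neutral hydroxy ester should re-close only slowly if it is oxidised without delay.

Step 4
Reactants: 4 methyl 2-[(4S,5R)-5-(hydroxymethyl)-2,2-dimethyl-1,3-dioxolan-4-yl]acetate
Product: 5 methyl 2-[(4S,5S)-5-formyl-2,2-dimethyl-1,3-dioxolan-4-yl]acetate
Conditions: Dess–Martin periodinane, NaHCO3, CH2Cl2, 0 °C to rt
Reagents that add atoms: none
Why: Dess–Martin oxidation gives the α-alkoxy aldehyde without amine base, so the cis-dioxolane centre next to the formyl group should not epimerise.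

Step 5
Reactants: 5 methyl 2-[(4S,5S)-5-formyl-2,2-dimethyl-1,3-dioxolan-4-yl]acetate; 6 vinylmagnesium bromide
Product: 7 methyl 2-[(4S,5R)-5-(1-hydroxyprop-2-enyl)-2,2-dimethyl-1,3-dioxolan-4-yl]acetate (both carbinol epimers)
Conditions: THF, −78 °C; AcOH quench at −78 °C
Reagents that add atoms: none
Why: Grignard 1,2-addition to the aldehyde is far faster than attack on the methyl ester at −78 °C, and the unselective new carbinol centre is erased by the next oxidation.

Step 6
Reactants: 7 methyl 2-[(4S,5R)-5-(1-hydroxyprop-2-enyl)-2,2-dimethyl-1,3-dioxolan-4-yl]acetate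
Product: 8 methyl 2-[(4S,5S)-2,2-dimethyl-5-(prop-2-enoyl)-1,3-dioxolan-4-yl]acetate (vinyl ketone)
Conditions: Dess–Martin periodinane, NaHCO3, CH2Cl2, 0 °C; used crude
Reagents that add atoms: none
Why: Dess–Martin oxidation of the allylic alcohol under neutral conditions should give the vinyl ketone without conjugate addition or epimerisation of the α-alkoxy centre.

Step 7
Reactants: 8 methyl 2-[(4S,5S)-2,2-dimethyl-5-(prop-2-enoyl)-1,3-dioxolan-4-yl]acetate
Product: 10 (3aS,4R,7aS)-4-ethenyl-2,2,4-trimethyltetrahydro-[1,3]dioxolo[4,5-c]pyran-6-one (δ-lactone; vinyl trans and methyl cis to the dioxolane oxygens), via tertiary bromomagnesium alkoxide 9 (not isolated)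
Conditions: MeMgBr (1.3 equiv), CH2Cl2/Et2O, −78 °C; then rt; aq. NH4Cl
Reagents that add atoms: methylmagnesium bromide, C[Mg]Br
Why: Cram-chelate-controlled Grignard 1,2-addition, in which magnesium bridges the ketone oxygen and the α-dioxolane oxygen and methyl enters from the face of the α-hydrogen (away from the C2 carbon), should set C4 as R with methyl cis and vinyl trans to the acetonide oxygens, after which the tertiary alkoxide closes onto the methyl ester by intramolecular transesterification.

Step 8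
Reactants: 10 (3aS,4R,7aS)-4-ethenyl-2,2,4-trimethyltetrahydro-[1,3]dioxolo[4,5-c]pyran-6-one
Product: 13 (3aS,4S,7aR)-2,2,7-trimethyl-3a,4,5,7a-tetrahydro-1,3-benzodioxole-4-carboxylic acid (all-cis C1 acid with C2/C3 acetonide and C4=C5 alkene), via silyl ketene acetal 11 (not isolated), via silyl ester 12 (not isolated)
Conditions: TBSOTf, Et3N, toluene, 0 °C to rt, then 110 °C; aq. K2CO3/MeOH, then citric acid to pH 4
Reagents that add atoms: tert-butyldimethylsilyl trifluoromethanesulfonate, CC(C)(C)[Si](C)(C)OS(=O)(=O)C(F)(F)F (its silyl group is carried by 11 and 12 and leaves on hydrolysis)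
Why: Soft enolisation with the silyl triflate and amine turns the lactone into the cyclic silyl ketene acetal 11, whose allyl vinyl ether unit C1=C7–O–C4–C5=C6 undergoes a concerted suprafacial [3,3] sigmatropic shift that forms C1–C6 and the C4=C5 double bond and breaks C4–O. The closest known reaction type is the Ireland–Claisen ring contraction of alkenyl-substituted lactones to cycloalkenecarboxylic acids. The cyclohexene closes by C–C bond formation between the ketene acetal carbon C1 and the vinyl terminus C6 through a boat-shaped, bicyclo[2.2.2]octane-like transition state with C1 and C4 as bridgeheads, the only geometry the lactone tether allows. The new stereocentre C1 is controlled by C4, because the vinyl group can bond only to the face of C1 on which it stands; with vinyl trans to the acetonide the carboxyl group emerges cis to the C2 and C3 oxygens. The step needs rearrangement to win over β-elimination of the C2 oxygen, which is secured by never forming a metal enolate: the neutral silyl ketene acetal has no driving force to expel alkoxide. Hydrolysis of the silyl ester 12 on work-up should give the acid.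

Step 9
Reactants: 13 (3aS,4S,7aR)-2,2,7-trimethyl-3a,4,5,7a-tetrahydro-1,3-benzodioxole-4-carboxylic acid
Product: 14 1-[(3aS,4S,7aR)-2,2,7-trimethyl-3a,4,5,7a-tetrahydro-1,3-benzodioxol-4-yl]ethan-1-one
Conditions: MeLi (2.2 equiv), THF, 0 °C; inverse quench into cold aq. NH4Cl
Reagents that add atoms: methyllithium, C[Li]
Why: Addition of methyllithium to the lithium carboxylate gives a dilithio gem-diolate that releases the methyl ketone only on work-up (classical acid to methyl ketone conversion), so over-addition is avoided and the epimerisable C1 centre of the ketone never meets base.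

Step 10
Reactants: 14 1-[(3aS,4S,7aR)-2,2,7-trimethyl-3a,4,5,7a-tetrahydro-1,3-benzodioxol-4-yl]ethan-1-one
Product: 15 1-[(3aS,4S,7aR)-2,2,7-trimethyl-3a,4,5,7a-tetrahydro-1,3-benzodioxol-4-yl]ethenyl trifluoromethanesulfonate
Conditions: KN(SiMe3)2, THF, −78 °C; PhNTf2, −78 to 0 °C
Reagents that add atoms: N-phenylbis(trifluoromethanesulfonimide), O=S(=O)(N(c1ccccc1)S(=O)(=O)C(F)(F)F)C(F)(F)F
Why: Kinetic enolisation takes the methyl group and not the hindered C1 methine, and O-triflation of the enolate gives the 1,1-disubstituted enol triflate, so C1 and the β-acetonide oxygen are not put at risk.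

Step 11
Reactants: 16 4-methylpent-3-en-1-ol
Product: 17 4-methylpent-3-enal
Conditions: Dess–Martin periodinane, NaHCO3, CH2Cl2, 0 °C; used as a cold solution
Reagents that add atoms: none
Why: Buffered Dess–Martin oxidation should give the β,γ-unsaturated aldehyde without moving the double bond into conjugation.

Step 12
Reactants: 15 1-[(3aS,4S,7aR)-2,2,7-trimethyl-3a,4,5,7a-tetrahydro-1,3-benzodioxol-4-yl]ethenyl trifluoromethanesulfonate; 17 4-methylpent-3-enal
Product: 18 2-[(3aS,4R,7aR)-2,2,7-trimethyl-3a,4,5,7a-tetrahydro-1,3-benzodioxol-4-yl]-6-methylhepta-1,5-dien-3-ol (both C8 epimers)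
Conditions: CrCl2 (4 equiv), NiCl2 (2 mol %), DMF, rt
Reagents that add atoms: none
Why: Nozaki–Hiyama–Kishi coupling (nickel activation of the alkenyl triflate, transfer to chromium, non-basic addition to the enolisable aldehyde) forms C7–C8 with the C7 methylene already in place, and the unselective C8 centre is corrected in the next two steps.

Step 13
Reactants: 18 2-[(3aS,4R,7aR)-2,2,7-trimethyl-3a,4,5,7a-tetrahydro-1,3-benzodioxol-4-yl]-6-methylhepta-1,5-dien-3-ol
Product: 19 2-[(3aS,4R,7aR)-2,2,7-trimethyl-3a,4,5,7a-tetrahydro-1,3-benzodioxol-4-yl]-6-methylhepta-1,5-dien-3-one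
Conditions: Dess–Martin periodinane, NaHCO3, CH2Cl2, 0 °C; short filtration, used at once
Reagents that add atoms: none
Why: Dess–Martin oxidation merges both C8 epimers into one α-methylene ketone under non-basic conditions that should leave the skipped C10=C11 double bond where it is.

Step 14
Reactants: 19 2-[(3aS,4R,7aR)-2,2,7-trimethyl-3a,4,5,7a-tetrahydro-1,3-benzodioxol-4-yl]-6-methylhepta-1,5-dien-3-one
Product: 20 (3S)-2-[(3aS,4R,7aR)-2,2,7-trimethyl-3a,4,5,7a-tetrahydro-1,3-benzodioxol-4-yl]-6-methylhepta-1,5-dien-3-ol (8S alcohol)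
Conditions: (R)-2-methyl-CBS-oxazaborolidine (0.5 equiv), catecholborane, toluene, −78 °C
Reagents that add atoms: none
Why: Corey–Bakshi–Shibata reduction, with the branched alkenyl group as the large and the C9 methylene as the small ketone substituent, should deliver hydride to one face under catalyst control and set C8 as S (the (R)-catalyst is chosen by analogy with the aryl methyl ketone model).

Step 15
Reactants: 20 (3S)-2-[(3aS,4R,7aR)-2,2,7-trimethyl-3a,4,5,7a-tetrahydro-1,3-benzodioxol-4-yl]-6-methylhepta-1,5-dien-3-ol; 21 angelic acid [(Z)-2-methylbut-2-enoic acid]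
Product: 23 (3S)-2-[(3aS,4R,7aR)-2,2,7-trimethyl-3a,4,5,7a-tetrahydro-1,3-benzodioxol-4-yl]-6-methylhepta-1,5-dien-3-yl (Z)-2-methylbut-2-enoate (C8 angelate), via mixed anhydride 22 (not isolated)
Conditions: 21, 2,4,6-trichlorobenzoyl chloride, Et3N, toluene, rt; then 20, 80 °C
Reagents that add atoms: 2,4,6-trichlorobenzoyl chloride, O=C(Cl)c1c(Cl)cc(Cl)cc1Cl (its acyl group is carried by 22 only)
Why: Yamaguchi esterification through the mixed anhydride is the established way to transfer the (Z)-acid without isomerisation to the tiglate, and C8 keeps its configuration because its C–O bond is not broken.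

Step 16
Reactants: 23 C8 angelate acetonide
Product: 24 (3S)-2-[(1R,5R,6S)-5,6-dihydroxy-4-methylcyclohex-3-en-1-yl]-6-methylhepta-1,5-dien-3-yl (Z)-2-methylbut-2-enoate (C2,C3-diol)
Conditions: AcOH/H2O (4:1), 40 °C
Reagents that add atoms: none
Why: Acid hydrolysis of the isopropylidene acetal frees the cis-diol, and the allylic ester and the three C=C bonds should tolerate aqueous acetic acid.

Step 17
Reactants: 24 C2,C3-diol
Product: 25 (1R,2S,3S,4S,5R,8S)-4,5-epoxy-2,3-diol 8-angelate (epoxide oxygen cis to both hydroxyls)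
Conditions: VO(acac)2 (5 mol %), t-BuOOH (1.1 equiv), CH2Cl2, 0 °C
Reagents that add atoms: tert-butyl hydroperoxide, CC(C)(C)OO
Why: Vanadium-catalysed hydroxyl-directed epoxidation delivers oxygen from the metal-bound C3 allylic (and C2 homoallylic) hydroxyl to the ring C4=C5 bond on their own face, setting C4 and C5 syn to the diol, while the undirected C10=C11 bond, the deactivated C7 methylene and the enoate are expected to react far more slowly.

Step 18
Reactants: 25 4,5-epoxy-2,3-diol 8-angelate
Product: 26 (1R,2S,3S,4S,5S,8S)-5-chloro-2,3,4-triol 8-angelate (Cl trans to the C4 hydroxyl; the three hydroxyls cis)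
Conditions: Ti(OiPr)4 (1.5 equiv), Et2NH·HCl (2 equiv), CH2Cl2, rt
Reagents that add atoms: diethylammonium chloride, CC[NH2+]CC.[Cl-]
Why: Titanium-mediated opening of a 2,3-epoxy alcohol by chloride at the carbon remote from the carbinol is an SN2 attack at secondary C5 anti to the epoxide oxygen (trans-diaxial, Fürst–Plattner), which inverts C5 and leaves the tertiary C4 oxygen in place.

Step 19
Reactants: 26 5-chloro-2,3,4-triol 8-angelate; 21 angelic acid
Product: 28 (1R,2S,3S,4S,5S,8S)-5-chloro-2,4-diol 3,8-di-angelate (target lacking the C10–C11 epoxide), via angeloyl chloride 27 (not isolated)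
Conditions: 21, 1-chloro-N,N,2-trimethylprop-1-en-1-amine, CH2Cl2, 0 °C; then 26, Ph2BOCH2CH2NH2 (10 mol %), iPr2NEt, MeCN, 0 °C to rt
Reagents that add atoms: 1-chloro-N,N,2-trimethylprop-1-en-1-amine, CC(C)=C(Cl)N(C)C (its chlorine is carried by 27 only)
Why: Borinic acid-catalysed regioselective acylation of a cyclic cis-1,2-diol activates the equatorial oxygen of the bound diol, which in the chair with axial C2–OH, axial C4–OH and equatorial C3–OH is O3 for either cis pair, so the acid chloride made under neutral conditions should acylate C3 and leave the shielded axial C2 and tertiary C4 hydroxyls free.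

Step 20
Reactants: 28 5-chloro-2,4-diol 3,8-di-angelate
Product: 29 CNP0158207.1, (1R,2S,3S,4S,5S,8S,10R)
Conditions: D-fructose-derived Shi ketone (1 equiv), KHSO5 (as 2KHSO5·KHSO4·K2SO4), NaHCO3 buffer (pH about 8), MeCN/dimethoxymethane/H2O, 0 °C
Reagents that add atoms: potassium peroxymonosulfate, [K+].[O-]S(=O)(=O)OO
Why: Shi asymmetric epoxidation, in which the chiral dioxirane attacks the electron-rich trisubstituted C10=C11 bond through the spiro transition state, should give the 10R epoxide, while the deactivated C7 methylene and the two enoate double bonds react far more slowly and the near-neutral buffer spares the chlorohydrin and the esters.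

Compound list
1 | 2-deoxy-D-ribose | O=CC[C@H](O)[C@H](O)CO | starting material
2 | 2-deoxy-3,4-O-isopropylidene-D-erythro-pentopyranose | OC1C[C@@H]2OC(C)(C)O[C@@H]2CO1 | intermediate
3 | 2-deoxy-3,4-O-isopropylidene-D-erythro-pentono-1,5-lactone | O=C1C[C@@H]2OC(C)(C)O[C@@H]2CO1 | intermediate
4 | methyl 2-[(4S,5R)-5-(hydroxymethyl)-2,2-dimethyl-1,3-dioxolan-4-yl]acetate | COC(=O)C[C@@H]1OC(C)(C)O[C@@H]1CO | intermediate
5 | methyl 2-[(4S,5S)-5-formyl-2,2-dimethyl-1,3-dioxolan-4-yl]acetate | COC(=O)C[C@@H]1OC(C)(C)O[C@@H]1C=O | intermediate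
6 | vinylmagnesium bromide | C=C[Mg]Br | starting material
7 | methyl 2-[(4S,5R)-5-(1-hydroxyprop-2-enyl)-2,2-dimethyl-1,3-dioxolan-4-yl]acetate (carbinol epimers) | COC(=O)C[C@@H]1OC(C)(C)O[C@@H]1C(O)C=C | intermediate
8 | methyl 2-[(4S,5S)-2,2-dimethyl-5-(prop-2-enoyl)-1,3-dioxolan-4-yl]acetate | COC(=O)C[C@@H]1OC(C)(C)O[C@@H]1C(=O)C=C | intermediate
9 | bromomagnesium alkoxide of methyl 2-[(4S,5S)-5-[(2R)-2-hydroxybut-3-en-2-yl]-2,2-dimethyl-1,3-dioxolan-4-yl]acetate | COC(=O)C[C@@H]1OC(C)(C)O[C@@H]1[C@](C)(O[Mg]Br)C=C | intermediate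
10 | (3aS,4R,7aS)-4-ethenyl-2,2,4-trimethyltetrahydro-[1,3]dioxolo[4,5-c]pyran-6-one | O=C1C[C@@H]2OC(C)(C)O[C@@H]2[C@@](C)(C=C)O1 | intermediate
11 | tert-butyldimethylsilyl ketene acetal of 10 | CC(C)(C)[Si](C)(C)OC1=C[C@@H]2OC(C)(C)O[C@@H]2[C@@](C)(C=C)O1 | intermediate
12 | tert-butyldimethylsilyl ester of 13 | CC(C)(C)[Si](C)(C)OC(=O)[C@H]1CC=C(C)[C@H]2OC(C)(C)O[C@@H]12 | intermediate
13 | (3aS,4S,7aR)-2,2,7-trimethyl-3a,4,5,7a-tetrahydro-1,3-benzodioxole-4-carboxylic acid | OC(=O)[C@H]1CC=C(C)[C@H]2OC(C)(C)O[C@@H]12 | intermediate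
14 | 1-[(3aS,4S,7aR)-2,2,7-trimethyl-3a,4,5,7a-tetrahydro-1,3-benzodioxol-4-yl]ethan-1-one | CC(=O)[C@H]1CC=C(C)[C@H]2OC(C)(C)O[C@@H]12 | intermediate
15 | 1-[(3aS,4S,7aR)-2,2,7-trimethyl-3a,4,5,7a-tetrahydro-1,3-benzodioxol-4-yl]ethenyl trifluoromethanesulfonate | C=C(OS(=O)(=O)C(F)(F)F)[C@H]1CC=C(C)[C@H]2OC(C)(C)O[C@@H]12 | intermediate
16 | 4-methylpent-3-en-1-ol | CC(C)=CCCO | starting material
17 | 4-methylpent-3-enal | CC(C)=CCC=O | intermediate
18 | 2-[(3aS,4R,7aR)-2,2,7-trimethyl-3a,4,5,7a-tetrahydro-1,3-benzodioxol-4-yl]-6-methylhepta-1,5-dien-3-ol (C8 epimers) | C=C(C(O)CC=C(C)C)[C@H]1CC=C(C)[C@H]2OC(C)(C)O[C@@H]12 | intermediate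
19 | 2-[(3aS,4R,7aR)-2,2,7-trimethyl-3a,4,5,7a-tetrahydro-1,3-benzodioxol-4-yl]-6-methylhepta-1,5-dien-3-one | C=C(C(=O)CC=C(C)C)[C@H]1CC=C(C)[C@H]2OC(C)(C)O[C@@H]12 | intermediate
20 | (3S)-2-[(3aS,4R,7aR)-2,2,7-trimethyl-3a,4,5,7a-tetrahydro-1,3-benzodioxol-4-yl]-6-methylhepta-1,5-dien-3-ol | C=C([C@@H](O)CC=C(C)C)[C@H]1CC=C(C)[C@H]2OC(C)(C)O[C@@H]12 | intermediate
21 | angelic acid, (Z)-2-methylbut-2-enoic acid | C/C=C(/C)C(=O)O | starting material
22 | (Z)-2-methylbut-2-enoic 2,4,6-trichlorobenzoic anhydride | C/C=C(/C)C(=O)OC(=O)c1c(Cl)cc(Cl)cc1Cl | intermediate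
23 | (3S)-2-[(3aS,4R,7aR)-2,2,7-trimethyl-3a,4,5,7a-tetrahydro-1,3-benzodioxol-4-yl]-6-methylhepta-1,5-dien-3-yl (Z)-2-methylbut-2-enoate | C=C([C@H](CC=C(C)C)OC(=O)/C(C)=C\C)[C@H]1CC=C(C)[C@H]2OC(C)(C)O[C@@H]12 | intermediate
24 | (3S)-2-[(1R,5R,6S)-5,6-dihydroxy-4-methylcyclohex-3-en-1-yl]-6-methylhepta-1,5-dien-3-yl (Z)-2-methylbut-2-enoate | C=C([C@H](CC=C(C)C)OC(=O)/C(C)=C\C)[C@H]1CC=C(C)[C@@H](O)[C@H]1O | intermediate
25 | (1R,2S,3S,4S,5R,8S)-4,5-epoxy-2,3-diol 8-angelate, epoxide cis to the hydroxyls | C=C([C@H](CC=C(C)C)OC(=O)/C(C)=C\C)[C@H]1C[C@H]2O[C@@]2(C)[C@@H](O)[C@H]1O | intermediate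
26 | (1R,2S,3S,4S,5S,8S)-5-chloro-2,3,4-triol 8-angelate | C=C([C@H](CC=C(C)C)OC(=O)/C(C)=C\C)[C@H]1C[C@H](Cl)[C@@](C)(O)[C@@H](O)[C@H]1O | intermediate
27 | angeloyl chloride, (Z)-2-methylbut-2-enoyl chloride | C/C=C(/C)C(Cl)=O | intermediate
28 | (1R,2S,3S,4S,5S,8S)-5-chloro-2,4-diol 3,8-di-angelate with C10=C11 alkene | C=C([C@H](CC=C(C)C)OC(=O)/C(C)=C\C)[C@H]1C[C@H](Cl)[C@@](C)(O)[C@@H](OC(=O)/C(C)=C\C)[C@H]1O | intermediate
29 | CNP0158207.1, (1R,2S,3S,4S,5S,8S,10R) | C=C([C@H](C[C@H]1OC1(C)C)OC(=O)/C(C)=C\C)[C@H]1C[C@H](Cl)[C@@](C)(O)[C@@H](OC(=O)/C(C)=C\C)[C@H]1O | target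

Total step count: 20. Longest linear sequence: 19 steps (steps 1 to 10 and 12 to 20, from 2-deoxy-D-ribose).

Steps most likely to fail

1. Step 19. The acylation may spread to the axial C2 hydroxyl, the acyl group may migrate between the cis hydroxyls, or the acyl donor may isomerise from Z to E during a slow reaction. The fallback blocks C2 first and sets out from 26. Treatment with 2-chloro-1,1,1-trimethoxyethane and PPTS should give the cyclic C2/C3 orthoester F1. Mild aqueous acetic acid opens such orthoesters to the axial ester, here the C2 chloroacetate F2 with C3–OH free. The mixed anhydride 22 (toluene, 60 °C) then acylates the only free secondary hydroxyl to give the C2 chloroacetate C3 angelate F3. Thiourea with NaHCO3 in EtOH/CH2Cl2 removes the chloroacetyl group selectively, and the route is rejoined at 28.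

2. Step 7. The vinyl ketone may polymerise, take up the Grignard reagent in the conjugate sense, or react with too little facial bias. The fallback carries the vinyl group as a silylated alkyne and sets out from 5. LiC≡CSiMe3 in THF at −78 °C gives the propargylic alcohols F4, and Dess–Martin oxidation gives the ynone F5, which can only add 1,2 and whose slim alkynyl group favours the chelate. MeMgBr under the same chelation control, followed by ring closure, gives the 6-methyl-6-(trimethylsilylethynyl) lactone F6. Bu4NF buffered with AcOH removes silicon to give the ethynyl lactone F7, and semi-hydrogenation over Pd/CaCO3 poisoned with Pb(OAc)2 (Lindlar catalyst) with quinoline under H2 returns to 10.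

3. Step 13. The skipped C10=C11 double bond may migrate into conjugation, or the α-methylene ketone may be lost to Michael-type addition during oxidation and handling. The fallback avoids the enone and builds the chain by enolate chemistry, setting out from 13. Coupling with MeNHOMe·HCl (EDC·HCl, HOBt, N-methylmorpholine) gives the N-methoxy-N-methylamide F8. 4-Methylpent-3-enylmagnesium bromide F9, made from 5-bromo-2-methylpent-2-ene and Mg, adds to give the ketone F10. KN(SiMe3)2 at −78 °C deprotonates the C8 methylene, and the (camphorsulfonyl)oxaziridine enantiomer that gives the drawn configuration is expected to hydroxylate the Z-enolate to the (8S)-hydroxy ketone F11. Et3SiCl and imidazole give the silyl ether F12, and the Tebbe reagent Cp2Ti(μ-Cl)(μ-CH2)AlMe2 methylenates the ketone without base to give the silyl-protected allylic alcohol F13. Bu4NF removes the silyl group, and the route is rejoined at 20.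

Further compounds
F1 | step 19 | cyclic C2/C3 2-(chloromethyl)-2-methoxy orthoester of 26 | C=C([C@H](CC=C(C)C)OC(=O)/C(C)=C\C)[C@H]1C[C@H](Cl)[C@@](C)(O)[C@H]2OC(CCl)(OC)O[C@@H]12
F2 | step 19 | C2 chloroacetate of 26 | C=C([C@H](CC=C(C)C)OC(=O)/C(C)=C\C)[C@H]1C[C@H](Cl)[C@@](C)(O)[C@@H](O)[C@H]1OC(=O)CCl
F3 | step 19 | C2 chloroacetate C3 angelate | C=C([C@H](CC=C(C)C)OC(=O)/C(C)=C\C)[C@H]1C[C@H](Cl)[C@@](C)(O)[C@@H](OC(=O)/C(C)=C\C)[C@H]1OC(=O)CCl
F4 | step 7 | methyl 2-[(4S,5R)-5-[1-hydroxy-3-(trimethylsilyl)prop-2-ynyl]-2,2-dimethyl-1,3-dioxolan-4-yl]acetate (carbinol epimers) | COC(=O)C[C@@H]1OC(C)(C)O[C@@H]1C(O)C#C[Si](C)(C)C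
F5 | step 7 | methyl 2-[(4S,5S)-2,2-dimethyl-5-[3-(trimethylsilyl)prop-2-ynoyl]-1,3-dioxolan-4-yl]acetate | COC(=O)C[C@@H]1OC(C)(C)O[C@@H]1C(=O)C#C[Si](C)(C)C
F6 | step 7 | 6-methyl-6-(trimethylsilylethynyl) analogue of lactone 10 | O=C1C[C@@H]2OC(C)(C)O[C@@H]2[C@@](C)(C#C[Si](C)(C)C)O1
F7 | step 7 | 6-ethynyl-6-methyl analogue of lactone 10 | O=C1C[C@@H]2OC(C)(C)O[C@@H]2[C@@](C)(C#C)O1
F8 | step 13 | N-methoxy-N-methylamide of 13 | CON(C)C(=O)[C@H]1CC=C(C)[C@H]2OC(C)(C)O[C@@H]12
F9 | step 13 | 4-methylpent-3-enylmagnesium bromide | CC(C)=CCC[Mg]Br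
F10 | step 13 | 1-[(3aS,4S,7aR)-2,2,7-trimethyl-3a,4,5,7a-tetrahydro-1,3-benzodioxol-4-yl]-5-methylhex-4-en-1-one | CC(C)=CCCC(=O)[C@H]1CC=C(C)[C@H]2OC(C)(C)O[C@@H]12
F11 | step 13 | (2S)-2-hydroxy derivative of F10 (8S hydroxy ketone) | CC(C)=CC[C@H](O)C(=O)[C@H]1CC=C(C)[C@H]2OC(C)(C)O[C@@H]12
F12 | step 13 | triethylsilyl ether of F11 | CC[Si](CC)(CC)O[C@@H](CC=C(C)C)C(=O)[C@H]1CC=C(C)[C@H]2OC(C)(C)O[C@@H]12
F13 | step 13 | triethylsilyl ether of 20 | C=C([C@H](CC=C(C)C)O[Si](CC)(CC)CC)[C@H]1CC=C(C)[C@H]2OC(C)(C)O[C@@H]12
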